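Slow is the word for these flasks: the first dusk reading gives starting material a half-life of 7.77 h at the charged reagent.

all flasks: starting material 0.050 M
- noon: reagent 0.43 equiv; scavenger 1.2 equiv; run made earlier
- dusk: reagent 0.63 equiv; scavenger 1.2 equiv; run made earlier
- red: reagent 0.500 equiv; scavenger 1.20 equiv; time 40 h
- grey: reagent 0.800 equiv; scavenger 1.20 equiv; time 40 h
- amber: reagent 1.00 equiv; scavenger 1.20 equiv; time 40 h

- noon (time / h: single product / %, starting material / %): 6.00: 26, 76; 12.0: 25, 66; 15.0: 30, 63; 25.0: 34, 62; 30.0: 36, 63
- dusk (time / h: single product / %, starting material / %): 2.50: 17, 80; 8.00: 37, 57; 12.0: 44, 56; 20.0: 45, 49; 30.0: 46, 46

(readings scatter by 2 percentage points)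

- what is said of single product includes crystals
- what is said of released group includes idle adduct
- crystals is a solid; its amount is given per volume of the solution
- on the list of suspects stand: starting material + reagent -> single product + released group; reagent + single product -> bis adduct + released group; starting material + released group <-> idle adduct; scavenger + released group -> scavenged by-product; crystals <-> single product

- final single product, as a percentage of the starting material charged, for each flask in turn (red, grey, amber)

My ladder has three rungs. On the fastest, which I assume, crystals keep pace and hold dissolved single product near a fixed level. On the second, over hours, reagent turns starting material into single product. If the assumed level holds, the second step against the first (the selectivity factor) runs as that level over starting material, so bis adduct grows with the logarithm of charged over remaining starting material.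

Bis adduct is what the two readings leave missing from the charge. Averaging the last 3 readings of each run, I get 8.56 % for noon and 6.80 % for dusk. Their mean, 7.68 %, is a reading with scatter behind it. I call it the bis level: bis adduct per unit of that logarithm.

Taking reagent as limiting reagent and assuming it fully spent, my balance with this scattered bis level estimates single product at 40.9 % in red, 61.3 % in grey and 70.5 % in amber.

The third rung is the tail. Near its end, I estimate a half-life of about 21.8 h for amber's reagent, and 40 h is less than 3 of these, so I put amber a little under its fully spent estimate.

The forecast, reckoned differently, stands lower at 40 %, 51 % and 54 %, and says: “Crystals might protect the product, but the data do not show this clearly”.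

The flasks give 41.3 %, 59.9 % and 67.9 % for red, grey and amber.

    starting material + reagent → single product + released group (k = 0.0610 /M/min)
    reagent + single product → bis adduct + released group (k = 0.0480 /M/min)
    starting material + released group ⇌ idle adduct, settled at all times (K = 45.0 /M)
    scavenger + released group → scavenged by-product (k = 1.10 /M/min)
    crystals ⇌ single product, rate k5*(cs5 - [single product]) while solid is left; crystals form when [single product] > cs5 (solubility = 3.90 mM, k = 0.0240 /min)

In grey at 40.0 h, single product less crystals is 7.87 % of the charge. Bis adduct over the logarithm of charged to remaining starting material comes to 7.65 % in grey at that time, against the carried 7.68 %. In amber, with 5.58 % of its reagent still present, the same quotient is 7.89 %.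

The readings come from a simulation with made-up constants.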